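One temperature cannot say what a change of temperature does, so the dusk run, made at 140 °C, cannot price the cooling of maple, birch and alder; what it can price is the concentration that sets the order of the split.

the same everywhere: coupling partner 1.05 equiv

|  | substrate | temperature | remark | time |
|---|---|---|---|---|
| dusk | 0.15 M | 140 °C | run made earlier |  |
| ash | 0.10 M | 140 °C |  | 6.0 min |
| maple | 0.10 M | 100 °C |  | 6.0 min |
| birch | 0.10 M | 120 °C |  | 6.0 min |
| alder | 0.10 M | 80 °C |  | 6.0 min |

dusk run (percent of the substrate charged)

| time / s | target / % | isomer of the product / % | side product / % |
|---|---|---|---|
| 10.0 | 5.5 | 13.0 | 31.5 |
| 15.0 | 5.3 | 12.9 | 33.9 |
| 25.0 | 5.1 | 15.0 | 36.2 |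
| 40.0 | 6.6 | 15.8 | 41.2 |
| 60.0 | 6.6 | 18.3 | 44.9 |
| 80.0 | 7.9 | 19.5 | 49.5 |

(readings scatter by 0.5 percentage points)

- what was read earlier has a scatter of 0.5 percentage points, one standard deviation
- steps thought possible: substrate <-> dormant form; substrate <-> tautomer; substrate + coupling partner -> isomer of the product; tautomer -> side product; coupling partner + tautomer -> target
- the earlier runs do not show what temperature does; that part of a forecast is a guess

1. the flask with the highest share of target in all that became target or isomer of the product or side product ("all alike" if they lie within 1.5 percentage points) (ash / maple / birch / alder / all alike)
2. share of target in all that became target or isomer of the product or side product, ash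
3. share of target in all that became target or isomer of the product or side product, maple
4. share of target in all that became target or isomer of the product or side product, birch
5. share of target in all that became target or isomer of the product or side product, alder

Besides going back to substrate, the tautomer has two exits to product: by itself to the side product, and with the coupling partner to the target. Its concentration stands in both rates and cancels from their ratio, so at one temperature the rate to target over the rate to side product goes with [partner] to the first order, and one concentration measures the split (the selectivity factor is [partner] over it):

c* = [partner] / (target / side product)

At the last dusk reading the partner is its charge less what target and isomer of the product took: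

[partner] = 0.116 M, target / side product = 0.160, c* = 0.729 M

We call this the crossover concentration, the [partner] at which the tautomer goes to target as fast as to side product at that temperature; it is a reading, carrying the scatter of 0.5 percentage points on a target of 7.9 %, and it sets amounts gathered over the run against the partner of the last moment. The new flasks charge 0.105 M of partner, far below that reading, so for ash at the full charge our reckoning gives target over side product of 0.144, and less as the partner is used. Our decision is to hold the charge and spend the runs on temperature, where c* itself may move by an amount we cannot reckon; for the cooler flasks we commit to no number.

The forecast does: 7.9 % for ash, 8.4 % for maple, 8.1 % for birch, 8.7 % for alder, hence all alike, adding “The temperature effect on selectivity is a guess”.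

The flasks give 7.95 % for ash, 21.5 % for maple, 13.6 % for birch and 26.4 % for alder, so the highest is alder.

    substrate ⇌ dormant form (K = 15.0, k = 0.00170 /s, Ea = 114 kJ/mol, ΔH = 5.00 kJ/mol)
    substrate ⇌ tautomer (K = 2.90, k = 0.00290 /s, Ea = 107 kJ/mol, ΔH = −25.0 kJ/mol)
    substrate + coupling partner → isomer of the product (k = 0.0240 /M/s, Ea = 69.0 kJ/mol)
    tautomer → side product (k = 0.00380 /s, Ea = 103 kJ/mol)
    coupling partner + tautomer → target (k = 0.0540 /M/s, Ea = 53.0 kJ/mol)
    (constants at 80 °C)

In alder at 6.00 min the partner stands at 0.0614 M, which with the dusk c* gives target over side product of 0.0842, but alder holds 1.08, so the c* read in alder is 0.0569 M, far below the dusk reading. At 1.47 min in alder the target step uses tautomer 1.2 times as fast as the side step.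

The neighbour of alder charged at 0.40 M of substrate ends with 0.127 M of partner, so the c* of alder gives target over side product of 2.23 at that end value. The computed flask holds 2.88, a share of target of 21.3 %.

(All runs are simulated with made-up constants, and the scatter is random.)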